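(The earlier runs and the new flask are simulated on assumed constants; the scatter is artificial.)

**Two roles.** The free catalyst in these flasks makes target, and by the last candidate step it can also be lost to target, one molecule for one molecule, as spent catalyst.

| flask | starting material | second substrate | free catalyst | remark | time |
|---|---|---|---|---|---|
| autumn | 41 mM (fed, over 4.0 h) | 41 mM | 0.71 mM | run made earlier |  |
| spring | 41 mM (fed, over 4.0 h) | 41 mM | 26 mM | run made earlier |  |
| Tuesday's | 41 mM (fed, over 4.0 h) | 41.0 mM | 1.2 mM |  | 6.0 d |
| Monday's | 41 mM (fed, over 4.0 h) | 41.0 mM | 3.0 mM |  | 6.0 d |
| Thursday's | 41 mM (fed, over 4.0 h) | 41.0 mM | 10 mM |  | 6.0 d |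
| Wednesday's | 41 mM (fed, over 4.0 h) | 41.0 mM | 30 mM |  | 6.0 d |

| run | time / d | target / % |
|---|---|---|
| autumn | 0.833 | 16.0 |
| autumn | 2.00 | 34.2 |
| autumn | 4.00 | 63.7 |
| autumn | 6.00 | 82.1 |
| spring | 1.67 | 56.1 |
| spring | 3.00 | 43.8 |
| spring | 5.00 | 38.4 |
| spring | 6.00 | 37.3 |

(each reading ± 1 percentage point)

- amount of target at the end, in percent of the starting material charged for Tuesday's, Monday's, Thursday's, Wednesday's, in this order
- the course of these numbers from the first flask to the last (falls, then rises / rises, then falls / rises all the way / hardly changes / falls all the way)

- candidate steps: starting material + free catalyst <-> catalyst intermediate A; catalyst intermediate A -> free catalyst + target; second substrate + free catalyst <-> catalyst intermediate B; catalyst intermediate B -> free catalyst + second product; free catalyst + target -> spent catalyst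
- "hardly changes" means that all values lie within two and a half points (for a concentration: within two and a half percent of the largest)

**Catalyst ceiling.** The spring run fell from 56.1% to 37.3% at 6.00 d. If each catalyst molecule takes one target molecule with it, 41 mM less 26 mM leaves 36.6%, and the reading lies within its scatter of that. So I took as my rule the catalyst ceiling, the end target as a share of the charge once the starting material has passed and the catalyst is spent, one minus c(free catalyst) over c(starting material): 97.1% for Tuesday's, 92.7% for Monday's, 75.6% for Thursday's and 26.8% for Wednesday's.

**Enough time?** My first objection was that the loss might not finish. Reckoning as if a flask held target and living catalyst and nothing else that touched them, the ratio of living catalyst to target should decay exponentially, and the spring readings at 3.00 d and 5.00 d give about 0.624 d⁻¹, a rate that scales with the ceiling in mM. Counting the target as present from the start, which overstates the time, I reckoned that ratio to shrink about 2300-fold for Thursday's, so I kept the ceiling there. For Wednesday's the same count, which makes this a low mark, gave 28.1%.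

**Enough turnovers?** My second objection concerned the small charges. Tuesday's needs 33.2 turnovers (the turnover number) to reach its ceiling, and the autumn catalyst had made 36.8 by 4.00 d, more than that. Putting that answer back in, though, at equal turnovers below its ceiling Tuesday's holds 1.69 times the autumn target in mM, so I expected its catalyst to be lost after fewer turnovers than the autumn count suggests. I could not reckon how many, so as a guess I let Tuesday's stop short of its ceiling by the 4.4 percentage points that separates it from Monday's ceiling. Monday's needs 12.7 turnovers, fewer than the autumn run's 19.7 at 2.00 d, so I kept its ceiling and held the first two flasks level, unable to order them.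

**The result.** The forecast, which differed from me by separating that pair, gave 90%, 92.5%, 75.7% and 28.5%, course rises, then falls, and said of Tuesday's that “it nearly finishes, but the catalyst is dying late”.

The flasks gave 93.0%, 92.6%, 75.7% and 29.9%, and the course falls all the way.

    starting material + free catalyst ⇌ catalyst intermediate A (K = 580 M⁻¹, k = 160 M⁻¹ h⁻¹)
    catalyst intermediate A → free catalyst + target (k = 0.550 h⁻¹)
    second substrate + free catalyst ⇌ catalyst intermediate B (K = 10.0 M⁻¹, k = 1400 M⁻¹ h⁻¹)
    catalyst intermediate B → free catalyst + second product (k = 5.70 h⁻¹)
    free catalyst + target → spent catalyst (k = 1.30 M⁻¹ h⁻¹)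

Tuesday's ended 4.1 points under its ceiling of 97.1%, with 4.3% of the starting material still in the flask and 89.9% of the catalyst spent. Wednesday's stood 3.1 points above its ceiling of 26.8% at 6.00 d, with 4.13% of its catalyst still free, and its target reached 26.8% at 60.0 d.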